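## Retrosynthetic overview
1. Remove the C2′–OH (enolate hydroxylation), then cut ring C by retro-Diels–Alder at C2′–C4 and C14′–C15. Both halves then become one monomer, dehydrozaluzanin C 11, used as dienophile (C4=C15) and, after 1,2-dehydrogenation, as diene 13 (C2′=C1′–C10′=C14′).
2. 11 comes from the 4α,10α-diol 10 by double anti-elimination. 10 comes from ketone 4 through a C3=C4 silyl enol ether, which masks the ketone during lactone selenenylation and then takes up the C4 oxygen.
3. Key disconnection: the five-membered ring A/A′ (C1–C5) and the seven-membered ring B/B′ of each half go back to the two six-membered rings of α-santonin 1. Returning C5 from C1 to C10 reverses a photochemical ring contraction (6 to 5) coupled with a ring expansion (6 to 7).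
4. Enabling feature: in ring A′ (C1′–C5′) the ketone C3′ sits between C2′ and the C15′-bearing C4′, and C1′ is bonded both to C5′ and to the trigonal, C14′-bearing C10′ of ring B′. This is the imprint of a 4-methylcyclohexa-2,5-dienone whose quaternary C10 carries the angular methyl group. The trans-lactone centres C6/C7 are already present in 1.
5. Ring order: the lactone rings are bought with 1, rings A/B and A′/B′ are formed in step 1, and ring C is formed last, in step 9.

Key step: step 1

Remark: guaiane numbering is used; unprimed locants are the half with the spiro carbon C4, primed locants the half with the tertiary alcohol C2′; α is the face of H-1, H-5 and H-7; commercial (−)-α-santonin carries the C6/C7 configuration of both halves.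

## Route

Step 1
Reactants: 1 (−)-α-santonin
Product: 3 isophotosantonic lactone (10α-hydroxy-3-oxo-1αH-guai-4-en-12,6α-olide), via cyclopropyl oxyallyl zwitterion 2 (not isolated)
Conditions: hν (medium-pressure Hg lamp, Pyrex), AcOH–H2O 1:1, N2, reflux
Reagents that add atoms: water, O
Why: Excitation of the cross-conjugated dienone and intersystem crossing lead to bonding between the two β-carbons C1 and C5, which gives the cyclopropyl oxyallyl zwitterion 2; aqueous acid protonates its oxygen before it can slip to the lumiketone. The C4 methyl group holds the positive charge at C4, so the cyclopropane bond C5–C10 breaks (C4=C5 forms) rather than C1–C10, which would give a spiro[4.5]decane, and water takes the tertiary C10 position. The net result is a 1,2-shift of C5 from C10 to C1: the six-membered ring A (C1–C5 plus C10) contracts to the cyclopentenone C1–C5, closed by the 3-exo C1–C5 bonding, and ring B grows from six to seven members when the shared C5–C10 bond of the bicyclo[4.1.0] unit is cut. The closest known reaction type is the photorearrangement of 4,4-disubstituted cyclohexa-2,5-dienones in protic acid to 5/7-fused hydroxy enones. C1 (H-1α) is controlled by the quaternary C10 and the ring B tether, which allow only the folding that puts C10 on the β face of the new five-membered ring with C9 exo, and C10 (10α-OH, 10β-CH3) arises by attack of water anti to the departing C5; C6, C7 and C11 are not touched. The step needs solvolysis to win over lumiketone formation and over secondary photolysis of 3, which the protic acidic medium, the Pyrex filter and stopping before full conversion should secure.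

Step 2
Reactants: 3 isophotosantonic lactone
Product: 4 10α-hydroxy-3-oxo-1α,4α,5αH-guaian-12,6α-olide
Conditions: H2 (1 atm), 10% Pd/C, EtOAc, rt
Reagents that add atoms: none
Why: Heterogeneous syn-hydrogenation of the tetrasubstituted enone C4=C5 should take place on the α face, the side of H-1 and away from C10 and its β-methyl group, which sets H-5α (cis-fused hydroazulene), while the C4 centre made here is erased in step 3.

Step 3
Reactants: 4 10α-hydroxy-3-oxo-1α,4α,5αH-guaian-12,6α-olide
Product: 5 3,10α-bis(triethylsilyloxy)-1α,5αH-guai-3-en-12,6α-olide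
Conditions: Et3SiOTf (2.5 equiv), Et3N, CH2Cl2, 0 °C to rt
Reagents that add atoms: triethylsilyl triflate, CC[Si](CC)(CC)OS(=O)(=O)C(F)(F)F
Why: Soft enolisation with a silyl triflate and Et3N under equilibrating conditions should give the more substituted C3=C4 silyl enol ether, which masks the ketone against the strong base of step 4 and marks C4 for oxidation, and the same reagent caps the tertiary C10 alcohol.

Step 4
Reactants: 5 3,10α-bis(triethylsilyloxy)-1α,5αH-guai-3-en-12,6α-olide
Product: 7 11β-phenylseleno-3,10α-bis(triethylsilyloxy)-1α,5αH-guai-3-en-12,6α-olide, via lithium lactone enolate 6 (not isolated)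
Conditions: LiN(iPr)2 (1.1 equiv), THF, −78 °C; PhSeBr (1.05 equiv), −78 °C
Reagents that add atoms: benzeneselenenyl bromide, Br[Se]c1ccccc1
Why: H-11 is the only acidic proton left, so the selenenylation of the lactone enolate should be clean, and selenium is expected on the β face, anti to H-7α, at a C11 centre that is removed again in step 5.

Step 5
Reactants: 7 11β-phenylseleno-3,10α-bis(triethylsilyloxy)-1α,5αH-guai-3-en-12,6α-olide
Product: 9 4α,10α-bis(triethylsilyloxy)-3-oxo-1α,5αH-guai-11(13)-en-12,6α-olide, via selenoxide 8 (not isolated)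
Conditions: mCPBA (2.1 equiv), CH2Cl2, −78 °C to rt
Reagents that add atoms: 3-chloroperbenzoic acid, O=C(OO)c1cccc(Cl)c1
Why: The peracid does two known jobs in one flask, a Rubottom oxidation of the electron-rich C3=C4 enol ether on the convex α face (face of H-1 and H-5), which sets the 4α-oxygen after silyl migration, and oxidation of the selenide to selenoxide 8, whose syn-elimination can only use a C13 hydrogen because H-7α is anti to the β-selenium, so the exocyclic α-methylene lactone should form.

Step 6
Reactants: 9 4α,10α-bis(triethylsilyloxy)-3-oxo-1α,5αH-guai-11(13)-en-12,6α-olide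
Product: 10 4α,10α-dihydroxy-3-oxo-1α,5αH-guai-11(13)-en-12,6α-olide
Conditions: HF·pyridine, MeCN, 0 °C
Reagents that add atoms: none
Why: Fluoride-mediated cleavage of both triethylsilyl ethers under mildly acidic conditions should leave the α-ketol, the lactone and its exocyclic alkene untouched and creates no stereocentre.

Step 7
Reactants: 10 4α,10α-dihydroxy-3-oxo-1α,5αH-guai-11(13)-en-12,6α-olide
Product: 11 dehydrozaluzanin C (3-oxoguaia-4(15),10(14),11(13)-trien-12,6α-olide)
Conditions: SOCl2 (3 equiv), pyridine, −20 to 0 °C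
Reagents that add atoms: none
Why: Anti-periplanar E2 dehydration of tertiary alcohols with SOCl2 in pyridine should give both exocyclic alkenes, because at C4 the α-oxygen is syn to H-5α and C3 carries no hydrogen, so only the C15 methyl group can deliver an anti hydrogen, and at C10 the α-oxygen is syn to H-1α and the freely rotating C14 methyl group reaches the anti arrangement more easily than H-9β of the seven-membered ring.

Step 8
Reactants: 11 dehydrozaluzanin C (one part of the material)
Product: 12 3-(tert-butyldimethylsilyloxy)guaia-2,4(15),10(14),11(13)-tetraen-12,6α-olide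
Conditions: tBuMe2SiOTf, Et3N, CH2Cl2, −78 to 0 °C
Reagents that add atoms: tert-butyldimethylsilyl triflate, CC(C)(C)[Si](C)(C)OS(=O)(=O)C(F)(F)F
Why: Soft enolisation can only go toward C2, since C4 is trigonal, and gives the cross-conjugated 2-silyloxy diene 12, whose s-trans-locked diene unit cannot cycloadd, without touching C1 or C5.

Step 9
Reactants: 12 3-(tert-butyldimethylsilyloxy)guaia-2,4(15),10(14),11(13)-tetraen-12,6α-olide; 11 dehydrozaluzanin C
Product: 14 2′-deoxy dimer (endo Diels–Alder adduct with H-2′α), via trienone 13 (not isolated)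
Conditions: Pd(OAc)2 (1.1 equiv), 11 (3 equiv), MeCN, rt to 40 °C
Reagents that add atoms: none
Why: Saegusa–Ito dehydrosilylation with loss of H-1 unveils the s-cis-locked dienone C14′=C10′–C1′=C2′ of 13, which should add as a 1-acyl diene to the more electrophilic exocyclic enone C4=C15 of 11 with ortho regiochemistry (C14′–C15 and C2′–C4) in an endo Diels–Alder reaction on the convex α face of 11 (face of H-1 and H-5), which sets the spiro centre C4 and, provisionally, C2′.

Step 10
Reactants: 14 2′-deoxy dimer
Product: 16 target CNP0269880.2, via sodium dienolate 15 (not isolated)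
Conditions: NaN(SiMe3)2 (1.0 equiv), THF, −78 °C; 2-(phenylsulfonyl)-3-phenyloxaziridine, −78 °C; AcOH
Reagents that add atoms: 2-(phenylsulfonyl)-3-phenyloxaziridine, O=S(=O)(c1ccccc1)N1OC1c1ccccc1
Why: The base removes the only doubly activated proton (H-2′, α to C3′=O and allylic to C1′=C10′, so either C2′ epimer of 14 converges on 15), and Davis hydroxylation of the extended enolate at its α-carbon should come from the α′ face, anti to the pseudo-axial acyl carbon C3 of the spiro ring and on the convex side of the primed hydroazulene (face of H-5′), which sets C2′.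

## Compound list
1 | (−)-α-santonin | C[C@H]1[C@@H]2CC[C@@]3(C)C=CC(=O)C(C)=C3[C@H]2OC1=O | starting material
2 | cyclopropyl oxyallyl zwitterion (1,5-cyclo form of 1) | C[C@H]1[C@@H]2CC[C@@]3(C)[C@@H]4[CH+]C([O-])=C(C)[C@@]43[C@H]2OC1=O | intermediate
3 | isophotosantonic lactone | CC1=C2[C@H]3OC(=O)[C@@H](C)[C@@H]3CC[C@@](C)(O)[C@@H]2CC1=O | intermediate
4 | 10α-hydroxy-3-oxo-1α,4α,5αH-guaian-12,6α-olide | C[C@@H]1[C@@H]2[C@H]3OC(=O)[C@@H](C)[C@@H]3CC[C@@](C)(O)[C@@H]2CC1=O | intermediate
5 | 3,10α-bis(triethylsilyloxy)-1α,5αH-guai-3-en-12,6α-olide | CC1=C(O[Si](CC)(CC)CC)C[C@@H]2[C@H]1[C@H]3OC(=O)[C@@H](C)[C@@H]3CC[C@@]2(C)O[Si](CC)(CC)CC | intermediate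
6 | lithium lactone enolate of 5 | [Li+].CC1=C(O[Si](CC)(CC)CC)C[C@@H]2[C@H]1[C@H]3OC([O-])=C(C)[C@@H]3CC[C@@]2(C)O[Si](CC)(CC)CC | intermediate
7 | 11β-phenylseleno derivative of 5 | CC1=C(O[Si](CC)(CC)CC)C[C@@H]2[C@H]1[C@H]3OC(=O)[C@](C)([Se]c4ccccc4)[C@@H]3CC[C@@]2(C)O[Si](CC)(CC)CC | intermediate
8 | 11β-selenoxide of the 4α-silyloxy ketone | C[C@@]1(O[Si](CC)(CC)CC)C(=O)C[C@@H]2[C@H]1[C@H]3OC(=O)[C@](C)([Se](=O)c4ccccc4)[C@@H]3CC[C@@]2(C)O[Si](CC)(CC)CC | intermediate
9 | 4α,10α-bis(triethylsilyloxy)-3-oxo-1α,5αH-guai-11(13)-en-12,6α-olide | C[C@@]1(O[Si](CC)(CC)CC)C(=O)C[C@@H]2[C@H]1[C@H]3OC(=O)C(=C)[C@@H]3CC[C@@]2(C)O[Si](CC)(CC)CC | intermediate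
10 | 4α,10α-dihydroxy-3-oxo-1α,5αH-guai-11(13)-en-12,6α-olide | C[C@@]1(O)C(=O)C[C@@H]2[C@H]1[C@H]3OC(=O)C(=C)[C@@H]3CC[C@@]2(C)O | intermediate
11 | dehydrozaluzanin C | C=C1C(=O)C[C@H]2C(=C)CC[C@H]3C(=C)C(=O)O[C@@H]3[C@H]21 | intermediate
12 | 3-(tert-butyldimethylsilyloxy)guaia-2,4(15),10(14),11(13)-tetraen-12,6α-olide | C=C1C(O[Si](C)(C)C(C)(C)C)=C[C@H]2C(=C)CC[C@H]3C(=C)C(=O)O[C@@H]3[C@H]21 | intermediate
13 | 3-oxoguaia-1,4(15),10(14),11(13)-tetraen-12,6α-olide (trienone) | C=C1C(=O)C=C2C(=C)CC[C@H]3C(=C)C(=O)O[C@@H]3[C@H]21 | intermediate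
14 | 2′-deoxy dimer (endo adduct, H-2′α) | C=C1C(=O)[C@@H]2C3=C(CC[C@H]4C(=C)C(=O)O[C@@H]4[C@@H]13)CC[C@]21C(=O)C[C@H]2C(=C)CC[C@H]3C(=C)C(=O)O[C@@H]3[C@H]21 | intermediate
15 | sodium dienolate of 14 | [Na+].C=C1C([O-])=C2C3=C(CC[C@H]4C(=C)C(=O)O[C@@H]4[C@@H]13)CC[C@]21C(=O)C[C@H]2C(=C)CC[C@H]3C(=C)C(=O)O[C@@H]3[C@H]21 | intermediate
16 | CNP0269880.2 | C=C1C(=O)[C@]2(O)C3=C(CC[C@H]4C(=C)C(=O)O[C@@H]4[C@@H]13)CC[C@]21C(=O)C[C@H]2C(=C)CC[C@H]3C(=C)C(=O)O[C@@H]3[C@H]21 | target

## Step count and risks
Total step count: 10. Longest linear sequence: 10 (1 to 16; compound 11 enters twice, in steps 8 and 9).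

The three steps most likely to fail:

1. **Step 10.**
   - What may go wrong: the oxidant may attack the wrong face of the planar dienolate. The base may deprotonate at C2 of the unprimed ketone instead, or add in conjugate fashion to the α-methylene lactones.
   - Fallback (sets out from 12, comes back at 16): the C2′ oxygen is brought in with the diene instead of being added last.
   - Rubottom oxidation of 12 with dimethyldioxirane on the convex face, followed by HF·pyridine, should give 2α-hydroxydehydrozaluzanin C F1.
   - Dess–Martin oxidation should give the 2,3-dione, which should rest as its diosphenol tautomer, 2-hydroxy-3-oxoguaia-1,4(15),10(14),11(13)-tetraen-12,6α-olide F2.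
   - F2 is a 1-hydroxy diene. It is combined with excess 11 in a polarity-matched endo [4+2] union (vinylogous Michael addition at C15, then aldol closure at C2′) on the α face of 11. This forms C2′–C4 and the tertiary alcohol together and gives 16.

2. **Step 7.**
   - What may go wrong: elimination next to the carbonyl group may be sluggish, chloride may substitute at C4, or a proton may be lost from C9 so that the ring alkene forms.
   - Fallback (sets out from 4, comes back at 11): the exocyclic enone is made by epoxide isomerisation.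
   - NaBH4 reduction of 4 from the α face should give 3β,10α-dihydroxy-1α,4α,5αH-guaian-12,6α-olide F3.
   - Double dehydration with Ph2S[OC(CF3)2Ph]2 (H-4α is anti to the 3β-oxygen) should give guaia-3,10(14)-dien-12,6α-olide F4.
   - mCPBA should epoxidise only the trisubstituted alkene, on the α face, to 3α,4α-epoxyguai-10(14)-en-12,6α-olide F5.
   - Al(OiPr)3 in hot toluene should isomerise F5 to 3α-hydroxyguaia-4(15),10(14)-dien-12,6α-olide F6.
   - LiN(iPr)2 (2.2 equiv) and PhSeBr should give the 11β-phenylseleno lactone F7, and H2O2 should give 3-epizaluzanin C F8.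
   - Dess–Martin oxidation of F8 gives 11.

3. **Step 9.**
   - What may go wrong: 12 may protodesilylate back to 11. Palladium may bind to the 1,1-disubstituted alkenes. The trienone may dimerise with itself instead of reacting in the cross sense.
   - Fallback (sets out from 12, comes back at 14): the diene is released without metal by selenoxide elimination.
   - PhSeCl should convert 12 on the convex face to 2α-phenylselenodehydrozaluzanin C F9.
   - Slow oxidation of F9 with H2O2 at 0 °C in the presence of excess 11 should release 13 by syn-elimination with H-1α. 13 stays at low stationary concentration, so it is captured by 11 to give 14.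

## Further compounds
F1 | step 10 | 2α-hydroxydehydrozaluzanin C | C=C1C(=O)[C@H](O)[C@H]2C(=C)CC[C@H]3C(=C)C(=O)O[C@@H]3[C@H]21
F2 | step 10 | 2-hydroxy-3-oxoguaia-1,4(15),10(14),11(13)-tetraen-12,6α-olide | C=C1C(=O)C(O)=C2C(=C)CC[C@H]3C(=C)C(=O)O[C@@H]3[C@H]21
F3 | step 7 | 3β,10α-dihydroxy-1α,4α,5αH-guaian-12,6α-olide | C[C@@H]1[C@@H]2[C@H]3OC(=O)[C@@H](C)[C@@H]3CC[C@@](C)(O)[C@@H]2C[C@@H]1O
F4 | step 7 | guaia-3,10(14)-dien-12,6α-olide | CC1=CC[C@H]2C(=C)CC[C@H]3[C@H](C)C(=O)O[C@@H]3[C@H]21
F5 | step 7 | 3α,4α-epoxyguai-10(14)-en-12,6α-olide | C[C@@]12O[C@@H]1C[C@H]3C(=C)CC[C@H]4[C@H](C)C(=O)O[C@@H]4[C@@H]23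
F6 | step 7 | 3α-hydroxyguaia-4(15),10(14)-dien-12,6α-olide | C=C1[C@H](O)C[C@H]2C(=C)CC[C@H]3[C@H](C)C(=O)O[C@@H]3[C@H]21
F7 | step 7 | 11β-phenylseleno-3α-hydroxyguaia-4(15),10(14)-dien-12,6α-olide | C=C1[C@H](O)C[C@H]2C(=C)CC[C@H]3[C@@](C)([Se]c4ccccc4)C(=O)O[C@@H]3[C@H]21
F8 | step 7 | 3-epizaluzanin C | C=C1[C@H](O)C[C@H]2C(=C)CC[C@H]3C(=C)C(=O)O[C@@H]3[C@H]21
F9 | step 9 | 2α-phenylselenodehydrozaluzanin C | C=C1C(=O)[C@H]([Se]c4ccccc4)[C@H]2C(=C)CC[C@H]3C(=C)C(=O)O[C@@H]3[C@H]21
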